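The data are calculated on assumed constants; the scatter is artificial.

By the last reading, at 15.0 min, the north-east run held 64% target, and the rise had stayed nearly straight: 10 percentage points in the 3.00 min from the first reading to the second, and 18 points in the 5.00 min from the third to the fourth.

the same everywhere: substrate 0.44 M; free catalyst 2 mol%
- north-east: coupling partner 2 equiv; run made earlier
- flask: coupling partner 1.00 equiv

- north-east (time / min: target / %): 2.00: 11; 5.00: 21; 10.0: 46; 15.0: 64

(standard deviation of a reading: 2 percentage points)

* factor on the rate of making target when 10% of the substrate are converted if free catalyst is charged twice over
* factor on the rate when 10% of the substrate are converted if free catalyst is charged at 10 mol% instead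

- the numbers in the tables scatter by 2 percentage points (one standard deviation)
- no earlier run changes the charge of free catalyst; that part of a forecast is a guess

I read that straight rise as a busy catalyst, so my first guess was a rate in proportion to the catalyst. I tested it in powers of ten. Going from 2 mol% to 10 mol% covers 0.699 of a power of ten, and this loading span, the base-ten logarithm of new loading over old, times the order in catalyst gives the logarithm of the rate factor. Doubling covers 0.301. Order 1 then gives factors of 2.00 and 5.00.

One objection was that the north-east run had 2 equiv of coupling partner and the flask has 1.00 equiv. But both rates in a factor share one partner charge and one conversion, so the base rate drops out of the logarithm. The harder objection was that no run varies the catalyst, and a catalyst sitting mostly as an inactive pair has the textbook order 0.5, which gives only 1.41 and 2.24. I therefore committed to the middle order, 0.750, which gives 1.68 and 3.34.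

The forecast gave 2 and 4.6, first order shaded slightly at the high loading: “The larger extrapolation is more likely to fall short”. Its second figure stands higher than mine.

The flask gave 1.70 and 2.55, lower than the forecast on both counts.

    substrate + free catalyst → catalyst intermediate A (k = 40.0 /M/min)
    2 catalyst intermediate B ⇌ resting dimer, settled at all times (K = 92.0 /M)
    catalyst intermediate B → catalyst intermediate C (k = 5.70 /min)
    catalyst intermediate C → free catalyst + target (k = 12.0 /min)
    coupling partner + catalyst intermediate A → catalyst intermediate B (k = 460 /M/min)

Dividing each logarithm by its span gives the order: 0.763 for the flask with doubled catalyst and 0.582 for the flask at 10 mol%, so the order is lower over the wider span. The run without the pairing of catalyst intermediate B to resting dimer shows at most the largest single effect, and it was made at 2 mol% and 10% conversion, not at 10 mol%: the order in free catalyst goes from 0.80 to 1.0, and the rate becomes 1.35 times the actual one.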